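**Plan**

1. Cadinane numbering is used: ring A = C1–C2–C3(OAc)–C4(CH3)=C5–C6, ring B = C1–C10(CH3)–C9(OAc)–C8–C7(=C11)–C6; C12 is the CH2O carbon and C13 the methyl on C11.
2. Retrosynthesis: the esters come off, the C3 carbinol goes back to the 4-en-3-one and that to a β-sulfonyl silyl enol ether; then the ring-fusion bond C1–C6 and the bond C4–C5 are cut together, which opens ring A and ring B to one acyclic chain C4–C3–C2–C1–C10–C9–C8–C7–C6–C5.
3. Enabling feature: ring A is a cyclohexene with oxygen on C3 next to the C4–C5 bond and shares only C1–C6 with ring B. A (1Z)-3-silyloxy diene C1=C2–C3=C4 and a sulfonyl-activated alkene C5=C6, joined by the four-carbon bridge C7–C10, therefore give both rings in one intramolecular [4+2] cycloaddition; the sulfonyl group on C5 is a helper that later leaves to create C4=C5.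
4. Forward order: C9/C10 by propargylation and inversion; a temporary δ-lactone (C12 carbonyl on the C9 oxygen) is closed by Dieckmann condensation and its enol triflate fixes the C7=C11 geometry (C12 cis to C8); Heck coupling adds C5/C6; the lactone is reduced open; the alkyne is acylated, enol-silylated and half-hydrogenated to the (Z)-diene; cycloaddition, elimination, reduction at C3 and acylations finish.
5. Stereochemistry: C10 from the (R)-propargylic alcohol 1 by chirality transfer, C9 by anti addition then Mitsunobu inversion, C1 and C6 in the cycloaddition ((Z)-diene geometry and allylic strain), C3 by hydride attack on the convex face.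

Key step: step 16

Remark: cadinane numbers are also used for the same atoms in the acyclic intermediates; β means the face of the bicycle that carries H1 and H6, α the opposite face.

**Route**

Step 1
Reactants: 1 (R)-4-(trimethylsilyl)but-3-yn-2-ol
Product: 2 (R)-4-(trimethylsilyl)but-3-yn-2-yl methanesulfonate
Conditions: MsCl, Et3N, CH2Cl2, −78 to 0 °C
Reagents that add atoms: methanesulfonyl chloride CS(=O)(=O)Cl
Why: Sulfonylation of the secondary propargylic alcohol at oxygen leaves the stereocentre untouched and provides the leaving group for the anti SN2′ metalation of step 2.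

Step 2
Reactants: 2 (R)-4-(trimethylsilyl)but-3-yn-2-yl methanesulfonate; 3 3-[(tert-butyldimethylsilyl)oxy]propanal
Product: 5 (3R,4S)-1-[(tert-butyldimethylsilyl)oxy]-4-methyl-6-(trimethylsilyl)hex-5-yn-3-ol, via allenylzinc 4 (not isolated)
Conditions: Pd(OAc)2 (5 mol %), PPh3 (5 mol %), Et2Zn (3 equiv), THF, −78 to −20 °C
Reagents that add atoms: none
Why: Palladium-catalysed propargylation (Marshall type): zerovalent palladium displaces the mesylate anti in an SN2′ sense, transmetalation with Et2Zn gives the axially chiral allenylzinc 4, and its addition to the aldehyde through a cyclic SE2′ transition state transfers the chirality of 2 to C10 (S) and sets the anti carbinol C9 (R).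

Step 3
Reactants: 5 (3R,4S)-1-[(tert-butyldimethylsilyl)oxy]-4-methyl-6-(trimethylsilyl)hex-5-yn-3-ol; 6 propanoic acid
Product: 7 (3S,4S)-1-[(tert-butyldimethylsilyl)oxy]-4-methyl-6-(trimethylsilyl)hex-5-yn-3-yl propanoate
Conditions: PPh3, DIAD, THF, 0 °C to rt
Reagents that add atoms: none
Why: Mitsunobu esterification: the C9 hydroxyl is activated as an alkoxyphosphonium ion and displaced by propanoate in an SN2 step, so C9 is inverted to S (the syn C9/C10 array of the target) and the C11–C13 unit is attached in the same step.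

Step 4
Reactants: 7 (3S,4S)-1-[(tert-butyldimethylsilyl)oxy]-4-methyl-6-(trimethylsilyl)hex-5-yn-3-yl propanoate
Product: 10 (3S,4S)-4-methyl-3-(propanoyloxy)-6-(trimethylsilyl)hex-5-ynoic acid, via alcohol 8 (not isolated), via aldehyde 9 (not isolated)
Conditions: CrO3, H2SO4, acetone/H2O, 0 °C
Reagents that add atoms: chromium trioxide O=[Cr](=O)=O; water O
Why: Jones oxidation: the acidic medium cleaves the primary silyl ether and chromic acid oxidises the freed alcohol 8 through aldehyde 9 (as its hydrate) to the acid, which leaves the secondary ester, the silylalkyne and C9/C10 untouched.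

Step 5
Reactants: 10 (3S,4S)-4-methyl-3-(propanoyloxy)-6-(trimethylsilyl)hex-5-ynoic acid
Product: 11 methyl (3S,4S)-4-methyl-3-(propanoyloxy)-6-(trimethylsilyl)hex-5-ynoate
Conditions: Me3SiCHN2, MeOH/PhMe, 0 °C
Reagents that add atoms: (trimethylsilyl)diazomethane C[Si](C)(C)C=[N+]=[N-]
Why: Esterification of the acid with (trimethylsilyl)diazomethane in methanol is neutral and fast, so the β-acyloxy group is not eliminated.

Step 6
Reactants: 11 methyl (3S,4S)-4-methyl-3-(propanoyloxy)-6-(trimethylsilyl)hex-5-ynoate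
Product: 12 (6S)-4-hydroxy-3-methyl-6-[(2S)-4-(trimethylsilyl)but-3-yn-2-yl]-5,6-dihydro-2H-pyran-2-one (enol form of the pyran-2,4-dione)
Conditions: LiN(SiMe3)2 (3 equiv), THF, −78 to 0 °C; then 1 M HCl
Reagents that add atoms: none
Why: Dieckmann (intramolecular Claisen) condensation: the propanoate enolate (C11) attacks the methyl ester carbonyl (C7) in a 6-exo-trig closure and the product is held as its doubly stabilised enolate until the acidic quench; C9 and C10 are not involved.

Step 7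
Reactants: 12 (6S)-4-hydroxy-3-methyl-6-[(2S)-4-(trimethylsilyl)but-3-yn-2-yl]-5,6-dihydro-2H-pyran-2-one
Product: 13 (6S)-3-methyl-2-oxo-6-[(2S)-4-(trimethylsilyl)but-3-yn-2-yl]-5,6-dihydro-2H-pyran-4-yl trifluoromethanesulfonate
Conditions: Tf2O, Et3N, CH2Cl2, −78 °C
Reagents that add atoms: trifluoromethanesulfonic anhydride O=S(=O)(OS(=O)(=O)C(F)(F)F)C(F)(F)F
Why: O-Sulfonylation of the vinylogous acid at the C7 oxygen gives the enol triflate; the six-membered ring holds C12 and C8 cis on the C7=C11 double bond, which is the geometry of the tetrasubstituted alkene of the target.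

Step 8
Reactants: 13 (6S)-3-methyl-2-oxo-6-[(2S)-4-(trimethylsilyl)but-3-yn-2-yl]-5,6-dihydro-2H-pyran-4-yl trifluoromethanesulfonate; 14 phenyl vinyl sulfone
Product: 15 (6S)-3-methyl-4-[(E)-2-(phenylsulfonyl)ethenyl]-6-[(2S)-4-(trimethylsilyl)but-3-yn-2-yl]-5,6-dihydro-2H-pyran-2-one
Conditions: Pd(OAc)2 (5 mol %), n-Bu4NCl, KOAc, DMF, 50 °C
Reagents that add atoms: none
Why: Mizoroki–Heck reaction: oxidative addition of the C7–OTf bond, syn insertion of the vinyl sulfone and syn β-hydride elimination give the (E)-dienyl sulfone, while cyclisation of the alkenylpalladium onto the silylalkyne is excluded inside the lactone because it would need a bridgehead double bond.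

Step 9
Reactants: 15 (6S)-3-methyl-4-[(E)-2-(phenylsulfonyl)ethenyl]-6-[(2S)-4-(trimethylsilyl)but-3-yn-2-yl]-5,6-dihydro-2H-pyran-2-one
Product: 17 (2E,5S,6S)-2,6-dimethyl-3-[(E)-2-(phenylsulfonyl)ethenyl]-8-(trimethylsilyl)oct-2-en-7-yne-1,5-diol, via lactol 16 (not isolated)
Conditions: i-Bu2AlH (3.5 equiv), CH2Cl2, −78 to −20 °C; aq. potassium sodium tartrate
Reagents that add atoms: none
Why: Hydride reduction of the unsaturated lactone by i-Bu2AlH passes the lactol and gives the primary allylic alcohol (C12) and the free C9 hydroxyl with the alkene geometry kept; the temporary ring has to go here because a C9–O–C12 bridge could not be carried into ring B without a bridgehead C7=C11 bond.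

Step 10
Reactants: 17 (2E,5S,6S)-2,6-dimethyl-3-[(E)-2-(phenylsulfonyl)ethenyl]-8-(trimethylsilyl)oct-2-en-7-yne-1,5-diol
Product: 18 (2E,5S,6S)-1-[(tert-butyldimethylsilyl)oxy]-2,6-dimethyl-3-[(E)-2-(phenylsulfonyl)ethenyl]-8-(trimethylsilyl)oct-2-en-7-yn-5-ol
Conditions: TBSCl, imidazole, CH2Cl2, 0 °C
Reagents that add atoms: tert-butyldimethylsilyl chloride CC(C)(C)[Si](C)(C)Cl
Why: Silylation with the bulky chlorosilane is selective for the primary allylic hydroxyl (C12) over the secondary C9 hydroxyl.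

Step 11
Reactants: 18 (2E,5S,6S)-1-[(tert-butyldimethylsilyl)oxy]-2,6-dimethyl-3-[(E)-2-(phenylsulfonyl)ethenyl]-8-(trimethylsilyl)oct-2-en-7-yn-5-ol
Product: 19 (2E,5S,6S)-1-[(tert-butyldimethylsilyl)oxy]-2,6-dimethyl-3-[(E)-2-(phenylsulfonyl)ethenyl]-8-(trimethylsilyl)oct-2-en-7-yn-5-yl acetate
Conditions: Ac2O, pyridine, DMAP (cat.), CH2Cl2, 0 °C to rt
Reagents that add atoms: acetic anhydride CC(=O)OC(C)=O
Why: Acetylation under nucleophilic catalysis by DMAP installs the C9 acetate of the target with retention.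

Step 12
Reactants: 19 (2E,5S,6S)-1-[(tert-butyldimethylsilyl)oxy]-2,6-dimethyl-3-[(E)-2-(phenylsulfonyl)ethenyl]-8-(trimethylsilyl)oct-2-en-7-yn-5-yl acetate
Product: 20 (2E,5S,6S)-1-[(tert-butyldimethylsilyl)oxy]-2,6-dimethyl-3-[(E)-2-(phenylsulfonyl)ethenyl]oct-2-en-7-yn-5-yl acetate
Conditions: AgNO3 (0.1 equiv), acetone/H2O, rt, dark
Reagents that add atoms: none
Why: Silver-catalysed protodesilylation cleaves only the alkynyl C–Si bond through the silver acetylide and leaves the silyl ether, the acetate and the vinyl sulfone alone, which a basic methanolysis would not.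

Step 13
Reactants: 20 (2E,5S,6S)-1-[(tert-butyldimethylsilyl)oxy]-2,6-dimethyl-3-[(E)-2-(phenylsulfonyl)ethenyl]oct-2-en-7-yn-5-yl acetate; 21 propanoyl chloride
Product: 22 (2E,5S,6S)-1-[(tert-butyldimethylsilyl)oxy]-2,6-dimethyl-9-oxo-3-[(E)-2-(phenylsulfonyl)ethenyl]undec-2-en-7-yn-5-yl acetate
Conditions: PdCl2(PPh3)2 (2 mol %), CuI (4 mol %), Et3N (1.2 equiv), THF, rt
Reagents that add atoms: none
Why: Acyl Sonogashira coupling: the copper acetylide of 20 is transferred to the acylpalladium species from 21 and reductive elimination gives the ynone, which brings in C3, C4 and C15 at the ketone oxidation level.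

Step 14
Reactants: 22 (2E,5S,6S)-1-[(tert-butyldimethylsilyl)oxy]-2,6-dimethyl-9-oxo-3-[(E)-2-(phenylsulfonyl)ethenyl]undec-2-en-7-yn-5-yl acetate
Product: 23 (2E,5S,6S,9Z)-1-[(tert-butyldimethylsilyl)oxy]-2,6-dimethyl-3-[(E)-2-(phenylsulfonyl)ethenyl]-9-[(triethylsilyl)oxy]undeca-2,9-dien-7-yn-5-yl acetate
Conditions: Et3SiOTf, Et3N, CH2Cl2, −78 °C
Reagents that add atoms: triethylsilyl trifluoromethanesulfonate CC[Si](CC)(CC)OS(=O)(=O)C(F)(F)F
Why: Soft enolisation of the ethyl ketone with silyl triflate and amine gives the silyl enol ether, expected as the (Z) isomer (methyl cis to oxygen), which places the C15 methyl on the outside of the later diene.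

Step 15
Reactants: 23 (2E,5S,6S,9Z)-1-[(tert-butyldimethylsilyl)oxy]-2,6-dimethyl-3-[(E)-2-(phenylsulfonyl)ethenyl]-9-[(triethylsilyl)oxy]undeca-2,9-dien-7-yn-5-yl acetate
Product: 24 (2E,5S,6S,7Z,9Z)-1-[(tert-butyldimethylsilyl)oxy]-2,6-dimethyl-3-[(E)-2-(phenylsulfonyl)ethenyl]-9-[(triethylsilyl)oxy]undeca-2,7,9-trien-5-yl acetate
Conditions: H2 (1 atm), Pd/CaCO3 poisoned with Pb(OAc)2 (Lindlar catalyst), quinoline, EtOAc/hexane, rt
Reagents that add atoms: none
Why: Lindlar semi-hydrogenation adds H2 syn to the alkyne only and gives the (Z)-C1=C2 double bond, completing the (1Z,3Z)-3-silyloxy diene; the poisoned catalyst leaves the alkenes, the sulfone and the enol ether.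

Step 16
Reactants: 24 (2E,5S,6S,7Z,9Z)-1-[(tert-butyldimethylsilyl)oxy]-2,6-dimethyl-3-[(E)-2-(phenylsulfonyl)ethenyl]-9-[(triethylsilyl)oxy]undeca-2,7,9-trien-5-yl acetate
Product: 25 cis-fused cycloadduct, 9α-acetoxy-12-[(tert-butyldimethylsilyl)oxy]-4β-methyl-5β-(phenylsulfonyl)-3-[(triethylsilyl)oxy]cadina-2,7(11)-diene (1β-H, 6β-H, 10β-CH3)
Conditions: PhMe (0.01 M), BHT (cat.), 130 °C, sealed tube
Reagents that add atoms: none
Why: Thermal, concerted but asynchronous intramolecular [4+2] cycloaddition of the electron-rich (1Z,3Z)-3-silyloxy diene (C1–C4) onto the sulfonyl-activated alkene C5=C6, the close precedent being intramolecular Diels–Alder reactions of 1,7,9-decatrienes that carry a terminal sulfonyl dienophile or a 2-silyloxy diene. Ring B closes through the four-carbon tether C7–C10 as a six-membered ring with the tether exo and chair-like, and ring A is the cyclohexene formed suprafacially on both components; the short tether allows only the fused regiochemistry (C1 to C6, C4 to C5). Because C10 sits on the inside (Z) position of the diene, the chain can reach C6 only through the transition state that places H1 and H6 on the same face, so the cis ring fusion (C6) is fixed by geometry and not by an endo/exo preference. C1 is set relative to C10 by allylic 1,3-strain across the (Z)-C1=C2 bond: H10 lies in the diene plane toward C3, the tether sits on the reacting face and the C10 methyl is anti to the new C1–C6 bond, which puts C2, the C10 methyl and the C9 acetoxy group all equatorial on ring B. C4 and C5 follow from the enol ether and (E)-sulfone geometries and are erased in step 17. The selectivity that matters is the π-facial one at C1, secured as described, together with cycloaddition outrunning a 1,5-hydrogen shift of the (Z)-diene, for which the sulfone-lowered LUMO and the silyloxy-raised HOMO are relied on.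

Step 17
Reactants: 25 cis-fused cycloadduct
Product: 27 (1R,6R,9S,10S)-9-acetoxy-12-[(tert-butyldimethylsilyl)oxy]cadina-4,7(11)-dien-3-one (cis-fused), via ketone 26 (not isolated)
Conditions: 0.5 M HCl, THF, 0 °C; then DBU, CH2Cl2, 0 °C
Reagents that add atoms: none
Why: Mild acid hydrolyses the silyl enol ether to the C3 ketone 26, and DBU then removes H4 and expels benzenesulfinate from C5 (E1cB), which creates the conjugated C4=C5 bond and removes the activating group in one operation.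

Step 18
Reactants: 27 (1R,6R,9S,10S)-9-acetoxy-12-[(tert-butyldimethylsilyl)oxy]cadina-4,7(11)-dien-3-one
Product: 28 (1R,3S,6R,9S,10S)-12-[(tert-butyldimethylsilyl)oxy]-3-hydroxycadina-4,7(11)-dien-9-yl acetate
Conditions: NaBH4, CeCl3·7H2O, MeOH, −78 °C
Reagents that add atoms: none
Why: Luche 1,2-reduction: in the cis-fused enone ring B hangs axially (through C10) under ring A, so hydride is delivered to the convex face that carries H1 and H6 and the 3α-alcohol (3S) should result.

Step 19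
Reactants: 28 (1R,3S,6R,9S,10S)-12-[(tert-butyldimethylsilyl)oxy]-3-hydroxycadina-4,7(11)-dien-9-yl acetate
Product: 29 (1R,3S,6R,9S,10S)-12-[(tert-butyldimethylsilyl)oxy]cadina-4,7(11)-diene-3,9-diyl diacetate
Conditions: Ac2O, pyridine, DMAP (cat.), CH2Cl2, 0 °C to rt
Reagents that add atoms: acetic anhydride CC(=O)OC(C)=O
Why: Acetylation of the allylic C3 hydroxyl with retention gives the second acetate of the target.

Step 20
Reactants: 29 (1R,3S,6R,9S,10S)-12-[(tert-butyldimethylsilyl)oxy]cadina-4,7(11)-diene-3,9-diyl diacetate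
Product: 30 (1R,3S,6R,9S,10S)-12-hydroxycadina-4,7(11)-diene-3,9-diyl diacetate
Conditions: HF·pyridine, pyridine, THF, 0 °C to rt
Reagents that add atoms: none
Why: Buffered HF·pyridine cleaves the primary silyl ether by Si–F bond formation without acyl migration or loss of the acetates.

Step 21
Reactants: 30 (1R,3S,6R,9S,10S)-12-hydroxycadina-4,7(11)-diene-3,9-diyl diacetate
Product: 31 (1R,3S,6R,9S,10S)-3,9-diacetoxycadina-4,7(11)-dien-12-yl formate (CNP0262962.2)
Conditions: HCO2H and Ac2O (50 °C, 2 h, then 0 °C); then 30, pyridine, CH2Cl2, 0 °C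
Reagents that add atoms: acetic formic anhydride CC(=O)OC=O, made in the flask from formic acid O=CO and acetic anhydride CC(=O)OC(C)=O
Why: Formyl transfer from the mixed anhydride, whose formyl carbonyl is the more electrophilic one, converts the only free (primary allylic) hydroxyl into the formate and gives the target.

**Compound list**

1 | (R)-4-(trimethylsilyl)but-3-yn-2-ol | C[C@@H](O)C#C[Si](C)(C)C | starting material
2 | (R)-4-(trimethylsilyl)but-3-yn-2-yl methanesulfonate | C[C@@H](OS(C)(=O)=O)C#C[Si](C)(C)C | intermediate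
3 | 3-[(tert-butyldimethylsilyl)oxy]propanal | O=CCCO[Si](C)(C)C(C)(C)C | starting material
4 | ethyl[(aS)-1-(trimethylsilyl)buta-1,2-dien-1-yl]zinc | CC[Zn]C([Si](C)(C)C)=[C@@]=C([H])C | intermediate (not isolated)
5 | (3R,4S)-1-[(tert-butyldimethylsilyl)oxy]-4-methyl-6-(trimethylsilyl)hex-5-yn-3-ol | C[Si](C)(C)C#C[C@H](C)[C@H](O)CCO[Si](C)(C)C(C)(C)C | intermediate
6 | propanoic acid | CCC(=O)O | starting material
7 | (3S,4S)-1-[(tert-butyldimethylsilyl)oxy]-4-methyl-6-(trimethylsilyl)hex-5-yn-3-yl propanoate | C[Si](C)(C)C#C[C@H](C)[C@@H](OC(=O)CC)CCO[Si](C)(C)C(C)(C)C | intermediate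
8 | (3S,4S)-1-hydroxy-4-methyl-6-(trimethylsilyl)hex-5-yn-3-yl propanoate | C[Si](C)(C)C#C[C@H](C)[C@@H](OC(=O)CC)CCO | intermediate (not isolated)
9 | (3S,4S)-4-methyl-1-oxo-6-(trimethylsilyl)hex-5-yn-3-yl propanoate | C[Si](C)(C)C#C[C@H](C)[C@@H](OC(=O)CC)CC=O | intermediate (not isolated)
10 | (3S,4S)-4-methyl-3-(propanoyloxy)-6-(trimethylsilyl)hex-5-ynoic acid | C[Si](C)(C)C#C[C@H](C)[C@@H](OC(=O)CC)CC(=O)O | intermediate
11 | methyl (3S,4S)-4-methyl-3-(propanoyloxy)-6-(trimethylsilyl)hex-5-ynoate | C[Si](C)(C)C#C[C@H](C)[C@@H](OC(=O)CC)CC(=O)OC | intermediate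
12 | (6S)-4-hydroxy-3-methyl-6-[(2S)-4-(trimethylsilyl)but-3-yn-2-yl]-5,6-dihydro-2H-pyran-2-one | C[Si](C)(C)C#C[C@H](C)[C@@H]1CC(O)=C(C)C(=O)O1 | intermediate
13 | (6S)-3-methyl-2-oxo-6-[(2S)-4-(trimethylsilyl)but-3-yn-2-yl]-5,6-dihydro-2H-pyran-4-yl trifluoromethanesulfonate | C[Si](C)(C)C#C[C@H](C)[C@@H]1CC(OS(=O)(=O)C(F)(F)F)=C(C)C(=O)O1 | intermediate
14 | phenyl vinyl sulfone | C=CS(=O)(=O)c1ccccc1 | starting material
15 | (6S)-3-methyl-4-[(E)-2-(phenylsulfonyl)ethenyl]-6-[(2S)-4-(trimethylsilyl)but-3-yn-2-yl]-5,6-dihydro-2H-pyran-2-one | C[Si](C)(C)C#C[C@H](C)[C@@H]1CC(/C=C/S(=O)(=O)c2ccccc2)=C(C)C(=O)O1 | intermediate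
16 | (6S)-3-methyl-4-[(E)-2-(phenylsulfonyl)ethenyl]-6-[(2S)-4-(trimethylsilyl)but-3-yn-2-yl]-5,6-dihydro-2H-pyran-2-ol (as aluminium alkoxide, both anomers) | C[Si](C)(C)C#C[C@H](C)[C@@H]1CC(/C=C/S(=O)(=O)c2ccccc2)=C(C)C(O)O1 | intermediate (not isolated)
17 | (2E,5S,6S)-2,6-dimethyl-3-[(E)-2-(phenylsulfonyl)ethenyl]-8-(trimethylsilyl)oct-2-en-7-yne-1,5-diol | C[Si](C)(C)C#C[C@H](C)[C@@H](O)C/C(/C=C/S(=O)(=O)c1ccccc1)=C(/C)CO | intermediate
18 | (2E,5S,6S)-1-[(tert-butyldimethylsilyl)oxy]-2,6-dimethyl-3-[(E)-2-(phenylsulfonyl)ethenyl]-8-(trimethylsilyl)oct-2-en-7-yn-5-ol | C[Si](C)(C)C#C[C@H](C)[C@@H](O)C/C(/C=C/S(=O)(=O)c1ccccc1)=C(/C)CO[Si](C)(C)C(C)(C)C | intermediate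
19 | (2E,5S,6S)-1-[(tert-butyldimethylsilyl)oxy]-2,6-dimethyl-3-[(E)-2-(phenylsulfonyl)ethenyl]-8-(trimethylsilyl)oct-2-en-7-yn-5-yl acetate | C[Si](C)(C)C#C[C@H](C)[C@@H](OC(C)=O)C/C(/C=C/S(=O)(=O)c1ccccc1)=C(/C)CO[Si](C)(C)C(C)(C)C | intermediate
20 | (2E,5S,6S)-1-[(tert-butyldimethylsilyl)oxy]-2,6-dimethyl-3-[(E)-2-(phenylsulfonyl)ethenyl]oct-2-en-7-yn-5-yl acetate | C#C[C@H](C)[C@@H](OC(C)=O)C/C(/C=C/S(=O)(=O)c1ccccc1)=C(/C)CO[Si](C)(C)C(C)(C)C | intermediate
21 | propanoyl chloride | CCC(=O)Cl | starting material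
22 | (2E,5S,6S)-1-[(tert-butyldimethylsilyl)oxy]-2,6-dimethyl-9-oxo-3-[(E)-2-(phenylsulfonyl)ethenyl]undec-2-en-7-yn-5-yl acetate | CCC(=O)C#C[C@H](C)[C@@H](OC(C)=O)C/C(/C=C/S(=O)(=O)c1ccccc1)=C(/C)CO[Si](C)(C)C(C)(C)C | intermediate
23 | (2E,5S,6S,9Z)-1-[(tert-butyldimethylsilyl)oxy]-2,6-dimethyl-3-[(E)-2-(phenylsulfonyl)ethenyl]-9-[(triethylsilyl)oxy]undeca-2,9-dien-7-yn-5-yl acetate | C/C=C(\O[Si](CC)(CC)CC)C#C[C@H](C)[C@@H](OC(C)=O)C/C(/C=C/S(=O)(=O)c1ccccc1)=C(/C)CO[Si](C)(C)C(C)(C)C | intermediate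
24 | (2E,5S,6S,7Z,9Z)-1-[(tert-butyldimethylsilyl)oxy]-2,6-dimethyl-3-[(E)-2-(phenylsulfonyl)ethenyl]-9-[(triethylsilyl)oxy]undeca-2,7,9-trien-5-yl acetate | C/C=C(\O[Si](CC)(CC)CC)/C=C\[C@H](C)[C@@H](OC(C)=O)C/C(/C=C/S(=O)(=O)c1ccccc1)=C(/C)CO[Si](C)(C)C(C)(C)C | intermediate
25 | cis-fused 9α-acetoxy-12-[(tert-butyldimethylsilyl)oxy]-4β-methyl-5β-(phenylsulfonyl)-3-[(triethylsilyl)oxy]cadina-2,7(11)-diene (1β-H, 6β-H, 10β-CH3) | CC[Si](CC)(CC)OC1=C[C@H]2[C@H](C)[C@@H](OC(C)=O)C/C(=C(/C)CO[Si](C)(C)C(C)(C)C)[C@H]2[C@H](S(=O)(=O)c3ccccc3)[C@@H]1C | intermediate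
26 | cis-fused 9α-acetoxy-12-[(tert-butyldimethylsilyl)oxy]-4β-methyl-5β-(phenylsulfonyl)cadin-7(11)-en-3-one | O=C1C[C@H]2[C@H](C)[C@@H](OC(C)=O)C/C(=C(/C)CO[Si](C)(C)C(C)(C)C)[C@H]2[C@H](S(=O)(=O)c3ccccc3)[C@@H]1C | intermediate (not isolated)
27 | (1R,6R,9S,10S)-9-acetoxy-12-[(tert-butyldimethylsilyl)oxy]cadina-4,7(11)-dien-3-one | O=C1C[C@H]2[C@H](C)[C@@H](OC(C)=O)C/C(=C(/C)CO[Si](C)(C)C(C)(C)C)[C@H]2C=C1C | intermediate
28 | (1R,3S,6R,9S,10S)-12-[(tert-butyldimethylsilyl)oxy]-3-hydroxycadina-4,7(11)-dien-9-yl acetate | O[C@H]1C[C@H]2[C@H](C)[C@@H](OC(C)=O)C/C(=C(/C)CO[Si](C)(C)C(C)(C)C)[C@H]2C=C1C | intermediate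
29 | (1R,3S,6R,9S,10S)-12-[(tert-butyldimethylsilyl)oxy]cadina-4,7(11)-diene-3,9-diyl diacetate | CC(=O)O[C@H]1C[C@H]2[C@H](C)[C@@H](OC(C)=O)C/C(=C(/C)CO[Si](C)(C)C(C)(C)C)[C@H]2C=C1C | intermediate
30 | (1R,3S,6R,9S,10S)-12-hydroxycadina-4,7(11)-diene-3,9-diyl diacetate | CC(=O)O[C@H]1C[C@H]2[C@H](C)[C@@H](OC(C)=O)C/C(=C(/C)CO)[C@H]2C=C1C | intermediate
31 | (1R,3S,6R,9S,10S)-3,9-diacetoxycadina-4,7(11)-dien-12-yl formate (CNP0262962.2) | CC(=O)O[C@H]1C[C@H]2[C@H](C)[C@@H](OC(C)=O)C/C(=C(/C)COC=O)[C@H]2C=C1C | target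

**Step count**

Total steps: 21. Longest linear sequence: 21 steps (from 1 to 31).

**Steps most likely to fail**

Step 16 (cycloaddition). The (Z)-diene may reach the reactive s-cis conformation too slowly, so that a 1,5-hydrogen shift from C10 or oligomerisation consumes it before ring closure. Fallback: the geometric constraint is given up for reactivity. The fallback sets out from ynone 22, which is semi-hydrogenated (H2, Lindlar catalyst, quinoline) to the (Z)-enone F1 and isomerised with catalytic DABCO (CH2Cl2, rt) to the (E)-enone F2. Soft enolisation (Et3SiOTf, Et3N) gives the (1E,3Z)-diene F3, whose cycloaddition (PhMe, 90–110 °C) should pass mainly through the tether-endo, sulfone-exo transition state to the cis-fused adduct F4 (the 4-epimer of 25), with some trans-fused isomer expected. Hydrolysis and DBU elimination as in step 17 bring the material back to enone 27, where the trans-fused isomer is removed by chromatography.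

Step 6 (Dieckmann condensation). Deprotonation at C8 of the methyl ester followed by E1cB loss of the propanoyloxy group from C9 may outrun the Claisen closure. Fallback: the C11 enolate is made without an amide base. The fallback sets out from alcohol 5, which is esterified under Mitsunobu conditions (PPh3, DIAD) with 2-bromopropanoic acid to the bromo ester F5 (both epimers at the CHBr carbon). Jones oxidation gives the acid F6 and Me3SiCHN2 the methyl ester F7. Activated zinc (Zn dust, Me3SiCl cat., THF, reflux) then forms the zinc enolate at C11, which closes onto the methyl ester in a Reformatsky-type Claisen condensation and returns to the route at pyranone 12.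

Step 3 (Mitsunobu inversion). The alkoxyphosphonium ion of the hindered carbinol may be displaced slowly by the weakly acidic propanoic acid, so that elimination or acyl transfer with retention competes. Fallback: inversion is done on a sulfonate. The fallback sets out from alcohol 5, which is converted (MsCl, Et3N, CH2Cl2) into the mesylate F8; displacement with caesium propanoate (EtCO2Cs, 18-crown-6, PhMe, 90 °C) inverts C9 and returns to the route at propanoate 7.

Further compounds
F1 | step 16 | (2E,5S,6S,7Z)-1-[(tert-butyldimethylsilyl)oxy]-2,6-dimethyl-9-oxo-3-[(E)-2-(phenylsulfonyl)ethenyl]undeca-2,7-dien-5-yl acetate | CCC(=O)/C=C\[C@H](C)[C@@H](OC(C)=O)C/C(/C=C/S(=O)(=O)c1ccccc1)=C(/C)CO[Si](C)(C)C(C)(C)C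
F2 | step 16 | (2E,5S,6S,7E)-1-[(tert-butyldimethylsilyl)oxy]-2,6-dimethyl-9-oxo-3-[(E)-2-(phenylsulfonyl)ethenyl]undeca-2,7-dien-5-yl acetate | CCC(=O)/C=C/[C@H](C)[C@@H](OC(C)=O)C/C(/C=C/S(=O)(=O)c1ccccc1)=C(/C)CO[Si](C)(C)C(C)(C)C
F3 | step 16 | (2E,5S,6S,7E,9Z)-1-[(tert-butyldimethylsilyl)oxy]-2,6-dimethyl-3-[(E)-2-(phenylsulfonyl)ethenyl]-9-[(triethylsilyl)oxy]undeca-2,7,9-trien-5-yl acetate | C/C=C(\O[Si](CC)(CC)CC)/C=C/[C@H](C)[C@@H](OC(C)=O)C/C(/C=C/S(=O)(=O)c1ccccc1)=C(/C)CO[Si](C)(C)C(C)(C)C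
F4 | step 16 | cis-fused 9α-acetoxy-12-[(tert-butyldimethylsilyl)oxy]-4α-methyl-5β-(phenylsulfonyl)-3-[(triethylsilyl)oxy]cadina-2,7(11)-diene (4-epimer of 25) | CC[Si](CC)(CC)OC1=C[C@H]2[C@H](C)[C@@H](OC(C)=O)C/C(=C(/C)CO[Si](C)(C)C(C)(C)C)[C@H]2[C@H](S(=O)(=O)c3ccccc3)[C@H]1C
F5 | step 6 | (3S,4S)-1-[(tert-butyldimethylsilyl)oxy]-4-methyl-6-(trimethylsilyl)hex-5-yn-3-yl 2-bromopropanoate | C[Si](C)(C)C#C[C@H](C)[C@@H](OC(=O)C(C)Br)CCO[Si](C)(C)C(C)(C)C
F6 | step 6 | (3S,4S)-3-[(2-bromopropanoyl)oxy]-4-methyl-6-(trimethylsilyl)hex-5-ynoic acid | C[Si](C)(C)C#C[C@H](C)[C@@H](OC(=O)C(C)Br)CC(=O)O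
F7 | step 6 | methyl (3S,4S)-3-[(2-bromopropanoyl)oxy]-4-methyl-6-(trimethylsilyl)hex-5-ynoate | C[Si](C)(C)C#C[C@H](C)[C@@H](OC(=O)C(C)Br)CC(=O)OC
F8 | step 3 | (3R,4S)-1-[(tert-butyldimethylsilyl)oxy]-4-methyl-6-(trimethylsilyl)hex-5-yn-3-yl methanesulfonate | C[Si](C)(C)C#C[C@H](C)[C@H](OS(C)(=O)=O)CCO[Si](C)(C)C(C)(C)C
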